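## The problem

The target is an 11,13-dihydrogermacranolide. A ten-membered carbocycle C1–C10 carries E trisubstituted olefins at C1=C10 and C4=C5 and is trans-fused at C6–C7 to a γ-lactone (O6–C12–C11–C7). C11 bears a methyl group and O8 bears the ester of (E)-4-hydroxy-2-(hydroxymethyl)but-2-enoic acid (germacrane numbering, used here for open-chain intermediates too). Four contiguous stereocentres, C6, C7, C8 and C11 (6R,7R,8R,11S), lie on one edge of the ring; everything else is olefin geometry. C7 is the pivot: it carries the bond to C11 and is flanked by the oxygenated carbons C6 and C8, so these three centres must be set together. C11 is epimerisable and can be controlled from C7, since its methyl group ends up trans to the C7 side chain. Closing the medium ring is costly and both olefins must emerge E, so the closure should not also have to create stereocentres. Three features are fragile: the 1,5-diene (transannular cyclisation in acid, Cope rearrangement on heating), the lactone once O8 is free under base (translactonisation to the 8,12-olide), and the side-chain enoate with two allylic hydroxyls, which cannot pass through basic or reducing steps. The enabling feature is that O6–C6–C7–C8–O8 is the pattern of a 2,3-epoxy-1-ol opened at its 2-position. Replacing the C7–C11 bond by an epoxide oxygen bridging C7 and C8 gives an epoxy alcohol whose O6 can carry C12–C11 as a malonate, so that C11 is delivered to C7 through a five-membered ring.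

## Retrosynthesis

**Side chain (O8–acyl bond).** Target 36 is traced to acetonide ester 35 and then to alcohol 28 and acid 33. The enoate would not survive the carbanion and electron-transfer steps of ring construction, so it is attached last. The seven-membered acetonide of 33 holds the two CH2O groups cis, which fixes the E geometry of the enoate and makes isomerisation during acylation impossible. The forward reaction must acylate a hindered secondary alcohol without forming a free C8 alkoxide.

**Ring bond C2–C3.** Alcohol 28 comes from silyl ether 27, which comes from macrocyclic sulfone 26 and this from the open-chain sulfone bromide 25. C2–C3 is the only ring bond that joins two allylic methylenes and is remote from every stereocentre, so both olefins can be made with defined geometry in open-chain pieces. Cuts at C5–C6 or C9–C10 would ask the ring closure to set a stereocentre or an olefin as well. The sulfone is placed on C2 and the bromide on C3: a carbanion at C3 would be vinylogously β to the C6–O bond and would expel the lactone carboxylate. The forward steps need a ten-membered alkylation at high dilution beside a lactone, and a desulfonylation that leaves C1=C10 in place.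

**The two arms.** Compound 25 is reached from 24, 23 and 21, all derived from the bis-ether 20. The C2 oxygen is carried as a PMB ether and the C3 oxygen as a primary TBS ether, so each arm can be unmasked in turn while the secondary O8 TBS ether stays.

**C11 methyl and the extra carboxyl.** Lactone 20 comes from 18 by enolate methylation, and 18 from 17 and 16 by silylation and demethoxycarbonylation. Methylation of the lactone enolate anti to the C7 side chain gives the isomer that is also the more stable one, so later base cannot erode it. O8 is silylated first so that no alkoxide can reach C12.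

**Key disconnection (C7–C11 and the lactone ring).** Lactone 16 is opened to epoxy malonate 15, the ester of anti epoxy alcohol 13 with acid chloride 14. This removes a ring, a C–C bond and the C7 stereocentre in one operation and reduces the stereochemical problem to an epoxy alcohol triad. A malonate is preferred to a simple ester because O6 is allylic: a reactive ester enolate would undergo Ireland–Claisen rearrangement, whereas the stabilised enolate only alkylates.

**The C6–C7–C8 triad.** Epoxy alcohol 13 comes from racemic trienol 12 by Sharpless kinetic resolution, and 12 from enal 8 and alkenyl iodide 11. Adding an alkenyl metal to a 2,3-epoxy aldehyde would leave C6 to weak substrate control. The kinetic resolution sets C6, C7 and C8 in one catalyst-controlled step with the anti relationship the key step needs. The price is that at most half of 12 is used; the other enantiomer can be returned to the racemate by oxidation and re-reduction of the carbinol.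

**Small pieces.** Enal 8 comes from dienol 7, enynol 6, bromide 4 and propargyl alcohol 5; bromide 4 comes from prenol 1 through 2 and 3. A PMB ether is used because an acetate would not survive the hydride step. Iodide 11 comes from 5 through 10. Acid 33 comes from but-2-yne-1,4-diol 29 through 30 and 31: syn hydrostannylation gives the cis diol needed for the ring-locked acetonide.

## Roads not taken

**Alternative 1:** The ring is cut at C9–C10. The precursor A1 is the finished lactone carrying a C8–C9 terminal epoxide and a C1–C10 methyl alkyne. Zerovalent nickel (Ni(cod)2, PBu3, Et3B) would join the epoxide terminus to the alkyne with syn delivery of hydrogen, closing the ring, setting C1=C10 as E and releasing the free C8 alcohol A2, which is the same compound as 28 of the present route.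

- Merits: no protection of O8, no sulfone, and an endgame shorter by about six steps. In step economy after the lactone it is clearly better.
- Weak points: regioselection on a methyl/alkyl alkyne is poor in this coupling, and closure of a strained ten-membered ring by this method is not established. A1 already needs all four stereocentres plus a configured epoxide next to C7, so the stereochemical problem is untouched.
- Against it, the chosen plan sets a ring closure of established type and a single reaction family that fixes C6, C7 and C8.

**Alternative 2:** The ring is cut at C5–C6. The E alkenyl iodide/aldehyde A3 would close with CrCl2 and catalytic NiCl2 to the cyclodecadienol A4, which is then lactonised.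

- Merits: alkenylchromium closure is the best-precedented way to make ten-membered germacrane rings and tolerates esters and silyl ethers. It needs no auxiliary group to remove, so its ring construction is more reliable than sulfone alkylation plus desulfonylation.
- Weak points: the C6 carbinol is created during the macrocyclisation, and only one epimer can give the trans lactone. Aldehyde A3 has an epimerisable C7 centre β to the C8 silyloxy group. The C7/C8/C11 triad must be built by separate acyclic stereocontrol.
- Against it, the chosen plan has C6, C7 and C8 fixed before the ring is closed, so the closure carries no stereochemical burden.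

**Alternative 3:** The ten-membered ring is hidden in a decalin. The eudesm-4-enolide 1β-mesylate A5, drawn from the sesquiterpene lactone chiral pool, would be hydroborated at C4=C5 and fragmented across C5–C10 by alkoxide activation of the borane. This gives A6, which is identical with 27.

- Merits: both E olefins and the ring arise stereospecifically in one step, and C6, C7 and C11 come from the pool. In olefin control it is better than any macrocyclisation.
- Weak points: A5 needs an oxygen at C8, a position that is neither present nor activated in the available eudesmanolides. The 1β-hydroxyl and the tetrasubstituted olefin must also be installed, and the hydroboration must be face- and regioselective beside a lactone. The adjustment sequence is long and uncertain.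
- Against it, the chosen plan carries O8 from the start as the epoxide oxygen.

Key step: step 12

Remark: sulfone 26 is carried as a mixture of C2 epimers, because that centre is erased in step 21. Abbreviations: TBS = tert-butyldimethylsilyl, PMB = 4-methoxybenzyl, DIPT = diisopropyl tartrate.

Step 1
Reactants: 1 prenol
Product: 2 prenyl PMB ether
Conditions: NaH, 4-methoxybenzyl chloride, Bu4NI (cat.), THF/DMF, 0 °C to rt
Reagents that add atoms: 4-methoxybenzyl chloride, COc1ccc(CCl)cc1
Why: Williamson etherification of a primary allylic alkoxide; the PMB ether survives the later hydride, oxidation and organometallic steps and is removable beside silyl ethers.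

Step 2
Reactants: 2 prenyl PMB ether
Product: 3 E allylic alcohol
Conditions: SeO2 (cat.), t-BuOOH, salicylic acid (cat.), CH2Cl2, rt
Reagents that add atoms: SeO2, O=[Se]=O; tert-butyl hydroperoxide, CC(C)(C)OO
Why: SeO2 allylic oxidation (ene reaction, then [2,3]-sigmatropic shift) oxidises the methyl group trans to the chain of a trisubstituted olefin, so the E alcohol should result; well known for prenyl ethers and esters.

Step 3
Reactants: 3 E allylic alcohol
Product: 4 E allylic bromide
Conditions: CBr4, PPh3, CH2Cl2, 0 °C
Reagents that add atoms: carbon tetrabromide, BrC(Br)(Br)Br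
Why: Appel bromination of a primary allylic alcohol; olefin geometry is not touched.

Step 4
Reactants: 4 E allylic bromide; 5 propargyl alcohol
Product: 6 enynol
Conditions: CuI (cat.), NaI (cat.), K2CO3, DMF, rt
Reagents that add atoms: none
Why: Copper-mediated coupling of a terminal alkyne with a primary allylic halide; the copper acetylide attacks the unhindered CH2 and the free hydroxyl is tolerated.

Step 5
Reactants: 6 enynol
Product: 7 (2E,5E)-dienol
Conditions: NaAlH2(OCH2CH2OMe)2, THF, 0 °C
Reagents that add atoms: none
Why: Alkoxide-directed trans-hydroalumination of a propargylic alcohol gives the E allylic alcohol (C7=C8); the isolated trisubstituted olefin and the PMB ether are inert.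

Step 6
Reactants: 7 (2E,5E)-dienol
Product: 8 (2E,5E)-dienal
Conditions: MnO2, CH2Cl2, rt
Reagents that add atoms: none
Why: Allylic oxidation with MnO2 is neutral, so the skipped diene should not be drawn into conjugation; 8 is used directly.

Step 7
Reactants: 5 propargyl alcohol
Product: 10 (E)-3-iodo-2-methylprop-2-en-1-ol, via alkenylalane 9 (not isolated)
Conditions: Me3Al, Cp2ZrCl2 (cat.), CH2Cl2, 0 °C to rt; then I2, THF, −30 °C
Reagents that add atoms: trimethylaluminium, C[Al](C)C; iodine, II
Why: Negishi carboalumination adds methyl and aluminium syn across the alkyne with aluminium at the terminus; iodinolysis with retention gives the E iodide, which fixes the C4=C5 geometry and the C15 methyl.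

Step 8
Reactants: 10 (E)-3-iodo-2-methylprop-2-en-1-ol
Product: 11 alkenyl iodide TBS ether
Conditions: tert-butyldimethylsilyl chloride, imidazole, DMF, rt
Reagents that add atoms: tert-butyldimethylsilyl chloride, CC(C)(C)[Si](C)(C)Cl
Why: Standard silylation; the free primary allylic hydroxyl would otherwise be the preferred site of the later titanium-catalysed epoxidation.

Step 9
Reactants: 8 (2E,5E)-dienal; 11 alkenyl iodide TBS ether
Product: 12 racemic trienol
Conditions: CrCl2, NiCl2 (cat.), DMSO, rt
Reagents that add atoms: none
Why: Nozaki–Hiyama–Kishi reaction: the alkenylchromium adds 1,2 to the aldehyde with retention of olefin geometry and is not basic, so the doubly allylic C9 methylene of 8 is not deprotonated. C6 is formed racemic on purpose and is resolved in step 10.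

Step 10
Reactants: 12 racemic trienol
Product: 13 anti epoxy alcohol
Conditions: Ti(OiPr)4 (0.1 equiv), D-(−)-DIPT (0.15 equiv), t-BuOOH (0.6 equiv), 4 Å sieves, CH2Cl2, −20 °C
Reagents that add atoms: tert-butyl hydroperoxide, CC(C)(C)OO
Why: Sharpless kinetic resolution: with the D-(−)-tartrate catalyst the (4S) enantiomer of 12 is epoxidised fast at the E-disubstituted C7=C8 olefin on the tartrate-controlled face, and secondary allylic alcohols give the anti (erythro) epoxy alcohol, so C6, C7 and C8 are fixed together. The C4=C5 olefin has the C15 methyl cis to the carbinol carbon, a pattern this catalyst epoxidises only sluggishly, and C1=C10 is not allylic to a free hydroxyl. The slow (4R) enantiomer of 12 remains and can be recycled by oxidation and re-reduction.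

Step 11
Reactants: 13 anti epoxy alcohol; 14 methyl 3-chloro-3-oxopropanoate
Product: 15 epoxy malonate
Conditions: pyridine, CH2Cl2, −20 to 0 °C
Reagents that add atoms: none
Why: Acylation of the secondary alcohol with an acid chloride under mild base; no stereocentre is touched and the epoxide is stable to pyridine.

Step 12
Reactants: 15 epoxy malonate
Product: 16 trans lactone alcohol
Conditions: NaH (1.05 equiv), THF, 0 to 40 °C; AcOH, 0 °C
Reagents that add atoms: none
Why: NaH removes the malonate proton of 15, the only acidic C–H, and the sodium enolate attacks C7 opposite the C7–O epoxide bond; this is an intramolecular SN2 epoxide opening by a tethered stabilised carbanion, known for esters of 2,3-epoxy alcohols. The closure is 5-exo-tet: the forming ring O6–C12–C11–C7–C6 has five members and the breaking C7–O bond lies outside it, whereas attack at C8 would be 6-endo and C8 has no activating group. C7 is inverted while C6 and C8 are untouched, so the anti triad of 15 becomes the trans disposition of the C5 and C8 substituents on the lactone; all three centres trace back to step 10. C11 forms as an enolisable centre that should settle trans to the C7 side chain and is erased in step 14. The released C8 alkoxide is quenched at once by the much more acidic C11–H, so the product rests as the β-dicarbonyl enolate, in which neither C12 nor the methyl ester is electrophilic; this should prevent translactonisation to the 8,12-olide before the acetic acid quench. A stabilised malonate enolate is used because O6 is allylic and a simple ester enolate would undergo Ireland–Claisen rearrangement. The s-cis ester geometry needed for closure is the main kinetic cost, hence the gentle warming.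

Step 13
Reactants: 16 trans lactone alcohol
Product: 17 O8 TBS ether
Conditions: TBSOTf, 2,6-lutidine, CH2Cl2, −78 to 0 °C
Reagents that add atoms: tert-butyldimethylsilyl trifluoromethanesulfonate, CC(C)(C)[Si](C)(C)OS(=O)(=O)C(F)(F)F
Why: Silylation of the hindered secondary alcohol under non-nucleophilic base; any O-silylated enol of the β-dicarbonyl unit is hydrolysed on work-up. With O8 capped, no alkoxide can reach C12 in later steps.

Step 14
Reactants: 17 O8 TBS ether
Product: 18 lactone with C11 methylene
Conditions: LiCl, H2O, DMSO, 130 °C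
Reagents that add atoms: none
Why: Krapcho demethoxycarbonylation: chloride dealkylates the methyl ester, the β-carboxy lactone loses CO2 and the enolate is protonated by water. Silyl and PMB ethers tolerate these neutral conditions.

Step 15
Reactants: 18 lactone with C11 methylene
Product: 20 (11S)-methyl lactone, via lithium enolate 19 (not isolated)
Conditions: LDA, THF, −78 °C; then MeI, −78 to −40 °C
Reagents that add atoms: iodomethane, CI; lithium diisopropylamide, CC(C)N([Li])C(C)C (lithium of 19 only)
Why: Alkylation of a β-substituted γ-lactone enolate occurs anti to the β-substituent; the bulky C8 side chain on C7 should direct methyl to the opposite face, giving the 11S centre. This trans isomer is also the thermodynamic one.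

Step 16
Reactants: 20 (11S)-methyl lactone
Product: 21 C2 allylic alcohol
Conditions: DDQ, CH2Cl2/pH 7 buffer, 0 °C
Reagents that add atoms: none
Why: Oxidative cleavage of the PMB ether by hydride abstraction and hydrolysis; silyl ethers, lactone and isolated olefins are inert when DDQ is limited to a slight excess.

Step 17
Reactants: 21 C2 allylic alcohol
Product: 23 C2 allylic sulfone, via allylic bromide 22 (not isolated)
Conditions: CBr4, PPh3, 2,6-lutidine, CH2Cl2, 0 °C; then PhSO2Na, DMF, rt
Reagents that add atoms: sodium benzenesulfinate, [Na+].[O-]S(=O)c1ccccc1; carbon tetrabromide, BrC(Br)(Br)Br (bromine of 22 only)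
Why: Appel bromination, then S-alkylation of sulfinate at the primary allylic carbon, the standard route to allylic sulfones; the buffer protects the primary silyl ether.

Step 18
Reactants: 23 C2 allylic sulfone
Product: 24 C3 allylic alcohol
Conditions: HF·pyridine, pyridine, THF, 0 °C
Reagents that add atoms: none
Why: Buffered HF·pyridine cleaves the unhindered primary allylic TBS ether much faster than the secondary, flanked O8 TBS ether.

Step 19
Reactants: 24 C3 allylic alcohol
Product: 25 sulfone bromide
Conditions: CBr4, PPh3, CH2Cl2, −20 °C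
Reagents that add atoms: carbon tetrabromide, BrC(Br)(Br)Br
Why: Appel bromination of the primary allylic alcohol; 25 is used without storage.

Step 20
Reactants: 25 sulfone bromide
Product: 26 macrocyclic sulfone
Conditions: LiN(SiMe3)2 (1.1 equiv), THF, −78 to 0 °C, slow addition of 25 at high dilution
Reagents that add atoms: none
Why: Intramolecular alkylation of an α-sulfonyl allyl carbanion by an allylic bromide, the established closure of E,E-cyclodeca-1,5-dienes and larger terpenoid rings by stabilised carbanions. The C2–H is the most acidic proton, α-attack gives the ten-membered ring, and γ-attack or SN2′ would require eight-membered rings containing an E olefin. No ring stereocentre is formed except the transient C2.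

Step 21
Reactants: 26 macrocyclic sulfone
Product: 27 silylated germacranolide
Conditions: Na(Hg), Na2HPO4, MeOH/THF, −20 °C
Reagents that add atoms: none
Why: Reductive desulfonylation by electron transfer, with protonation of the allyl anion at the less substituted C2 terminus so that the trisubstituted C1=C10 olefin is kept; the buffered, cold medium leaves lactone and silyl ether intact.

Step 22
Reactants: 27 silylated germacranolide
Product: 28 8β-hydroxy germacranolide
Conditions: Bu4NF, AcOH (1:1), THF, rt
Reagents that add atoms: none
Why: Fluoride desilylation buffered with acetic acid, so that no free C8 alkoxide (translactonisation) and no strong acid (transannular cyclisation) is present.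

Step 23
Reactants: 29 but-2-yne-1,4-diol
Product: 30 (E)-stannyl diol
Conditions: Bu3SnH, PdCl2(PPh3)2 (cat.), THF, rt
Reagents that add atoms: tributyltin hydride, CCCC[SnH](CCCC)CCCC
Why: Palladium-catalysed hydrostannylation is a syn addition; on the symmetric alkyne there is no regiochemical issue and the two CH2OH groups end up cis.

Step 24
Reactants: 30 (E)-stannyl diol
Product: 31 stannyl dioxepine
Conditions: 2,2-dimethoxypropane, PPTS (cat.), CH2Cl2, rt
Reagents that add atoms: 2,2-dimethoxypropane, COC(C)(C)OC
Why: Acetonide formation across the cis-1,4-diol gives the 4,7-dihydro-1,3-dioxepine, which locks the olefin geometry in a ring.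

Step 25
Reactants: 31 stannyl dioxepine
Product: 33 dioxepine carboxylic acid, via vinyllithium 32 (not isolated)
Conditions: n-BuLi, THF, −78 °C; then CO2; cold dilute HCl to pH 4
Reagents that add atoms: carbon dioxide, O=C=O; n-butyllithium, [Li]CCCC (lithium of 32 only)
Why: Tin–lithium exchange with retention, then carboxylation; β-elimination of the allylic oxygen from 32 is disfavoured because the ring holds the C–O bonds out of the plane of the C–Li bond.

Step 26
Reactants: 28 8β-hydroxy germacranolide; 33 dioxepine carboxylic acid
Product: 35 acetonide ester, via mixed anhydride 34 (not isolated)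
Conditions: 33, 2,4,6-trichlorobenzoyl chloride, Et3N, THF, rt; then 28, DMAP, toluene, rt
Reagents that add atoms: 2,4,6-trichlorobenzoyl chloride, O=C(Cl)c1c(Cl)cc(Cl)cc1Cl (aroyl group of 34 only)
Why: Yamaguchi esterification acylates hindered secondary alcohols without generating an alkoxide; the ring-locked enoate cannot isomerise under DMAP.

Step 27
Reactants: 35 acetonide ester
Product: 36 CNP0272217.1
Conditions: PPTS (cat.), MeOH, 0 °C to rt
Reagents that add atoms: none
Why: Acetal exchange of the labile seven-membered acetonide under weakly acidic conditions should leave the diene untouched; the liberated C4′ hydroxyl is trans to the ester carbonyl and cannot lactonise.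

## Compound list

1 | 3-methylbut-2-en-1-ol (prenol) | CC(C)=CCO | starting material
2 | 1-methoxy-4-{[(3-methylbut-2-en-1-yl)oxy]methyl}benzene | CC(C)=CCOCc1ccc(OC)cc1 | intermediate
3 | (2E)-4-[(4-methoxybenzyl)oxy]-2-methylbut-2-en-1-ol | OC/C(C)=C/COCc1ccc(OC)cc1 | intermediate
4 | 1-({[(2E)-4-bromo-3-methylbut-2-en-1-yl]oxy}methyl)-4-methoxybenzene | BrC/C(C)=C/COCc1ccc(OC)cc1 | intermediate
5 | prop-2-yn-1-ol (propargyl alcohol) | C#CCO | starting material
6 | (5E)-7-[(4-methoxybenzyl)oxy]-5-methylhept-5-en-2-yn-1-ol | OCC#CC/C(C)=C/COCc1ccc(OC)cc1 | intermediate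
7 | (2E,5E)-7-[(4-methoxybenzyl)oxy]-5-methylhepta-2,5-dien-1-ol | OC/C=C/C/C(C)=C/COCc1ccc(OC)cc1 | intermediate
8 | (2E,5E)-7-[(4-methoxybenzyl)oxy]-5-methylhepta-2,5-dienal | O=C/C=C/C/C(C)=C/COCc1ccc(OC)cc1 | intermediate
9 | (E)-alkenylalane Me2Al–CH=C(CH3)–CH2–O–AlMe2 | C[Al](C)/C=C(\C)CO[Al](C)C | intermediate
10 | (2E)-3-iodo-2-methylprop-2-en-1-ol | OC/C(C)=C/I | intermediate
11 | tert-butyl{[(2E)-3-iodo-2-methylprop-2-en-1-yl]oxy}dimethylsilane | CC(C)(C)[Si](C)(C)OC/C(C)=C/I | intermediate
12 | rac-(2E,5E,8E)-1-[(tert-butyldimethylsilyl)oxy]-10-[(4-methoxybenzyl)oxy]-2,8-dimethyldeca-2,5,8-trien-4-ol | C/C(CO[Si](C)(C)C(C)(C)C)=C\C(O)/C=C/C/C(C)=C/COCc1ccc(OC)cc1 | intermediate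
13 | (2E,4R,5R,6R,8E)-1-[(tert-butyldimethylsilyl)oxy]-5,6-epoxy-10-[(4-methoxybenzyl)oxy]-2,8-dimethyldeca-2,8-dien-4-ol (6R,7R,8R in germacrane numbering) | C/C(CO[Si](C)(C)C(C)(C)C)=C\[C@@H](O)[C@H]1O[C@@H]1C/C(C)=C/COCc1ccc(OC)cc1 | intermediate
14 | methyl 3-chloro-3-oxopropanoate | COC(=O)CC(Cl)=O | starting material
15 | methyl (2E,4R,5S,6R,8E)-1-[(tert-butyldimethylsilyl)oxy]-5,6-epoxy-10-[(4-methoxybenzyl)oxy]-2,8-dimethyldeca-2,8-dien-4-yl propanedioate | C/C(CO[Si](C)(C)C(C)(C)C)=C\[C@@H](OC(=O)CC(=O)OC)[C@H]1O[C@@H]1C/C(C)=C/COCc1ccc(OC)cc1 | intermediate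
16 | methyl (3R,4R,5R)-5-{(1E)-3-[(tert-butyldimethylsilyl)oxy]-2-methylprop-1-en-1-yl}-4-{(1R,3E)-1-hydroxy-5-[(4-methoxybenzyl)oxy]-3-methylpent-3-en-1-yl}-2-oxooxolane-3-carboxylate | C/C(CO[Si](C)(C)C(C)(C)C)=C\[C@H]1OC(=O)[C@@H](C(=O)OC)[C@@H]1[C@H](O)C/C(C)=C/COCc1ccc(OC)cc1 | intermediate
17 | methyl (3R,4S,5R)-5-{(1E)-3-[(tert-butyldimethylsilyl)oxy]-2-methylprop-1-en-1-yl}-4-{(1R,3E)-1-[(tert-butyldimethylsilyl)oxy]-5-[(4-methoxybenzyl)oxy]-3-methylpent-3-en-1-yl}-2-oxooxolane-3-carboxylate | C/C(CO[Si](C)(C)C(C)(C)C)=C\[C@H]1OC(=O)[C@@H](C(=O)OC)[C@@H]1[C@H](O[Si](C)(C)C(C)(C)C)C/C(C)=C/COCc1ccc(OC)cc1 | intermediate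
18 | (4S,5R)-5-{(1E)-3-[(tert-butyldimethylsilyl)oxy]-2-methylprop-1-en-1-yl}-4-{(1R,3E)-1-[(tert-butyldimethylsilyl)oxy]-5-[(4-methoxybenzyl)oxy]-3-methylpent-3-en-1-yl}oxolan-2-one | C/C(CO[Si](C)(C)C(C)(C)C)=C\[C@H]1OC(=O)C[C@@H]1[C@H](O[Si](C)(C)C(C)(C)C)C/C(C)=C/COCc1ccc(OC)cc1 | intermediate
19 | lithium enolate of 18 (C11=C12–O–Li) | C/C(CO[Si](C)(C)C(C)(C)C)=C\[C@H]1OC([O-])=C[C@@H]1[C@H](O[Si](C)(C)C(C)(C)C)C/C(C)=C/COCc1ccc(OC)cc1.[Li+] | intermediate
20 | (3S,4S,5R)-5-{(1E)-3-[(tert-butyldimethylsilyl)oxy]-2-methylprop-1-en-1-yl}-4-{(1R,3E)-1-[(tert-butyldimethylsilyl)oxy]-5-[(4-methoxybenzyl)oxy]-3-methylpent-3-en-1-yl}-3-methyloxolan-2-one | C/C(CO[Si](C)(C)C(C)(C)C)=C\[C@H]1OC(=O)[C@@H](C)[C@@H]1[C@H](O[Si](C)(C)C(C)(C)C)C/C(C)=C/COCc1ccc(OC)cc1 | intermediate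
21 | (3S,4S,5R)-5-{(1E)-3-[(tert-butyldimethylsilyl)oxy]-2-methylprop-1-en-1-yl}-4-{(1R,3E)-1-[(tert-butyldimethylsilyl)oxy]-5-hydroxy-3-methylpent-3-en-1-yl}-3-methyloxolan-2-one | C/C(CO[Si](C)(C)C(C)(C)C)=C\[C@H]1OC(=O)[C@@H](C)[C@@H]1[C@H](O[Si](C)(C)C(C)(C)C)C/C(C)=C/CO | intermediate
22 | 5-bromo analogue of 21 (C2 allylic bromide, same stereocentres) | C/C(CO[Si](C)(C)C(C)(C)C)=C\[C@H]1OC(=O)[C@@H](C)[C@@H]1[C@H](O[Si](C)(C)C(C)(C)C)C/C(C)=C/CBr | intermediate
23 | (3S,4S,5R)-4-{(1R,3E)-5-(benzenesulfonyl)-1-[(tert-butyldimethylsilyl)oxy]-3-methylpent-3-en-1-yl}-5-{(1E)-3-[(tert-butyldimethylsilyl)oxy]-2-methylprop-1-en-1-yl}-3-methyloxolan-2-one | C/C(CO[Si](C)(C)C(C)(C)C)=C\[C@H]1OC(=O)[C@@H](C)[C@@H]1[C@H](O[Si](C)(C)C(C)(C)C)C/C(C)=C/CS(=O)(=O)c1ccccc1 | intermediate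
24 | (3S,4S,5R)-4-{(1R,3E)-5-(benzenesulfonyl)-1-[(tert-butyldimethylsilyl)oxy]-3-methylpent-3-en-1-yl}-5-[(1E)-3-hydroxy-2-methylprop-1-en-1-yl]-3-methyloxolan-2-one | C/C(CO)=C\[C@H]1OC(=O)[C@@H](C)[C@@H]1[C@H](O[Si](C)(C)C(C)(C)C)C/C(C)=C/CS(=O)(=O)c1ccccc1 | intermediate
25 | (3S,4S,5R)-4-{(1R,3E)-5-(benzenesulfonyl)-1-[(tert-butyldimethylsilyl)oxy]-3-methylpent-3-en-1-yl}-5-[(1E)-3-bromo-2-methylprop-1-en-1-yl]-3-methyloxolan-2-one | C/C(CBr)=C\[C@H]1OC(=O)[C@@H](C)[C@@H]1[C@H](O[Si](C)(C)C(C)(C)C)C/C(C)=C/CS(=O)(=O)c1ccccc1 | intermediate
26 | (3S,3aS,4R,6E,10E,11aR)-8-(benzenesulfonyl)-4-[(tert-butyldimethylsilyl)oxy]-3,6,10-trimethyl-3a,4,5,8,9,11a-hexahydrocyclodeca[b]furan-2(3H)-one, mixture of epimers at ring position 8 (germacrane C2) | C/C1=C\[C@H]2OC(=O)[C@@H](C)[C@@H]2[C@H](O[Si](C)(C)C(C)(C)C)C/C(C)=C/C(S(=O)(=O)c3ccccc3)C1 | intermediate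
27 | (3S,3aS,4R,6E,10E,11aR)-4-[(tert-butyldimethylsilyl)oxy]-3,6,10-trimethyl-3a,4,5,8,9,11a-hexahydrocyclodeca[b]furan-2(3H)-one | C/C1=C\[C@H]2OC(=O)[C@@H](C)[C@@H]2[C@H](O[Si](C)(C)C(C)(C)C)C/C(C)=C/CC1 | intermediate
28 | (3S,3aR,4R,6E,10E,11aR)-4-hydroxy-3,6,10-trimethyl-3a,4,5,8,9,11a-hexahydrocyclodeca[b]furan-2(3H)-one | C/C1=C\[C@H]2OC(=O)[C@@H](C)[C@@H]2[C@H](O)C/C(C)=C/CC1 | intermediate
29 | but-2-yne-1,4-diol | OCC#CCO | starting material
30 | (2E)-2-(tributylstannyl)but-2-ene-1,4-diol | OC/C=C(/[Sn](CCCC)(CCCC)CCCC)CO | intermediate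
31 | tributyl(2,2-dimethyl-4,7-dihydro-1,3-dioxepin-5-yl)stannane | CC1(C)OCC=C([Sn](CCCC)(CCCC)CCCC)CO1 | intermediate
32 | (2,2-dimethyl-4,7-dihydro-1,3-dioxepin-5-yl)lithium | CC1(C)OCC=C([Li])CO1 | intermediate
33 | 2,2-dimethyl-4,7-dihydro-1,3-dioxepine-5-carboxylic acid | CC1(C)OCC=C(C(=O)O)CO1 | intermediate
34 | 2,2-dimethyl-4,7-dihydro-1,3-dioxepine-5-carboxylic 2,4,6-trichlorobenzoic anhydride | CC1(C)OCC=C(C(=O)OC(=O)c2c(Cl)cc(Cl)cc2Cl)CO1 | intermediate
35 | (3S,3aR,4R,6E,10E,11aR)-3,6,10-trimethyl-2-oxo-2,3,3a,4,5,8,9,11a-octahydrocyclodeca[b]furan-4-yl 2,2-dimethyl-4,7-dihydro-1,3-dioxepine-5-carboxylate | C/C1=C\[C@H]2OC(=O)[C@@H](C)[C@@H]2[C@H](OC(=O)C3=CCOC(C)(C)OC3)C/C(C)=C/CC1 | intermediate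
36 | (3S,3aR,4R,6E,10E,11aR)-3,6,10-trimethyl-2-oxo-2,3,3a,4,5,8,9,11a-octahydrocyclodeca[b]furan-4-yl (2E)-4-hydroxy-2-(hydroxymethyl)but-2-enoate (CNP0272217.1; 6R,7R,8R,11S in germacrane numbering) | C/C1=C\[C@H]2OC(=O)[C@@H](C)[C@@H]2[C@H](OC(=O)/C(=C/CO)CO)C/C(C)=C/CC1 | target

## Step count and least certain steps

Total: 27 steps. Longest linear sequence: 22 steps (steps 1–6, 9–22, 26, 27).

**Step 12 (key step).** The closure may be slow, because the ester must adopt the s-cis geometry and C7 is flanked by two oxygenated carbons. Acyl transfer from the released C8 alkoxide to the methyl ester or to C12, or attack at C8, could then compete. Fallback, from 13: the tether is changed to the (phenylsulfonyl)acetate ester F1 (phenylsulfonylacetic acid, DCC, DMAP). Its softer carbanion (NaH or DBU) should close in the same 5-exo sense to the α-sulfonyl lactone alcohol F2, which has no second ester for the alkoxide to attack. Silylation (TBSOTf, 2,6-lutidine) gives the silyl ether F3, and reductive desulfonylation with aluminium amalgam, Al(Hg), in wet THF returns to the route at 18.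

**Step 20 (ring closure).** Oligomerisation, or proton transfer from C11–H to the sulfonyl carbanion with slow closure of the strained ring, may outrun cyclisation. Fallback, from 21: HF·pyridine removes the primary silyl ether to give the diol F4, and CBr4/PPh3 gives the bis(allylic bromide) F5. Zerovalent nickel, Ni(CO)4 in N-methylpyrrolidone at high dilution, couples the two allylic termini reductively and returns to the route at 27, with no sulfone to remove. Olefin geometry is less secure by this path, which is why it is not the first choice.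

**Step 21 (desulfonylation).** Protonation of the intermediate allyl anion at C10 instead of C2 would move the olefin to C1=C2, and E/Z leakage is possible. Fallback, from 26: PdCl2(dppp) (cat.) with excess LiBHEt3 in THF. The lactone is first reduced to the diolate, which also removes the ionisable allylic carboxylate at C6. Hydride is then delivered through the π-allylpalladium intermediate to the less substituted C2 terminus, giving the 6,12-diol F6. Oxidative lactonisation with TEMPO/PhI(OAc)2 (primary alcohol to lactol to lactone) returns to the route at 27.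

**Step 10 (kinetic resolution).** Discrimination between the two allylic olefins or between the enantiomers may be incomplete, and half of 12 is lost in any case. Fallback, from 7: Sharpless epoxidation with D-(−)-DIPT gives the primary epoxy alcohol F7, and Parikh–Doering oxidation gives the epoxy aldehyde F8. Addition of the alkenyllithium made from 11 (t-BuLi, Et2O, −78 °C) gives 13 together with its C6 epimer F9. Dess–Martin oxidation of the mixture gives the epoxy enone F10, and chelation-controlled reduction with Zn(BH4)2, which gives anti epoxy alcohols from α,β-epoxy ketones, returns to the route at 13.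

**Step 27 (final deprotection).** The acid needed for acetal exchange may start transannular cyclisation of the 1,5-diene. Fallback, from 30 and 28: the diol is silylated (Et3SiCl, imidazole) to the bis(triethylsilyl) stannane F11. Tin–lithium exchange and CO2 at −78 °C give the acid F12, and Yamaguchi esterification with 28 gives the ester F13. Bu4NF buffered with AcOH removes both silyl groups and returns to the route at 36.

## Further compounds

F1 | step 12 | (phenylsulfonyl)acetate ester of 13 | C/C(CO[Si](C)(C)C(C)(C)C)=C\[C@@H](OC(=O)CS(=O)(=O)c1ccccc1)[C@H]2O[C@@H]2C/C(C)=C/COCc3ccc(OC)cc3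
F2 | step 12 | α-(phenylsulfonyl) trans lactone alcohol (C11 epimers) | C/C(CO[Si](C)(C)C(C)(C)C)=C\[C@H]1OC(=O)C(S(=O)(=O)c2ccccc2)[C@@H]1[C@H](O)C/C(C)=C/COCc3ccc(OC)cc3
F3 | step 12 | O8 TBS ether of F2 | C/C(CO[Si](C)(C)C(C)(C)C)=C\[C@H]1OC(=O)C(S(=O)(=O)c2ccccc2)[C@@H]1[C@H](O[Si](C)(C)C(C)(C)C)C/C(C)=C/COCc3ccc(OC)cc3
F4 | step 20 | C2,C3 diol (O8 TBS, 11S-methyl lactone) | C/C(CO)=C\[C@H]1OC(=O)[C@@H](C)[C@@H]1[C@H](O[Si](C)(C)C(C)(C)C)C/C(C)=C/CO
F5 | step 20 | C2,C3 bis(allylic bromide) | C/C(CBr)=C\[C@H]1OC(=O)[C@@H](C)[C@@H]1[C@H](O[Si](C)(C)C(C)(C)C)C/C(C)=C/CBr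
F6 | step 21 | 8-O-TBS germacra-1(10),4-diene-6,12-diol | C/C1=C\[C@@H](O)[C@H]([C@H](C)CO)[C@H](O[Si](C)(C)C(C)(C)C)C/C(C)=C/CC1
F7 | step 10 | [(2R,3R)-3-{(2E)-4-[(4-methoxybenzyl)oxy]-2-methylbut-2-en-1-yl}oxiran-2-yl]methanol | OC[C@H]1O[C@@H]1C/C(C)=C/COCc2ccc(OC)cc2
F8 | step 10 | (2S,3R)-3-{(2E)-4-[(4-methoxybenzyl)oxy]-2-methylbut-2-en-1-yl}oxirane-2-carbaldehyde | O=C[C@H]1O[C@@H]1C/C(C)=C/COCc2ccc(OC)cc2
F9 | step 10 | C6 epimer of 13 (4S,5R,6R) | C/C(CO[Si](C)(C)C(C)(C)C)=C\[C@H](O)[C@H]1O[C@@H]1C/C(C)=C/COCc2ccc(OC)cc2
F10 | step 10 | epoxy enone (C6 ketone of 13) | C/C(CO[Si](C)(C)C(C)(C)C)=C\C(=O)[C@H]1O[C@@H]1C/C(C)=C/COCc2ccc(OC)cc2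
F11 | step 27 | (E)-1,4-bis[(triethylsilyl)oxy]-2-(tributylstannyl)but-2-ene | CC[Si](CC)(CC)OC/C=C(/[Sn](CCCC)(CCCC)CCCC)CO[Si](CC)(CC)CC
F12 | step 27 | (E)-4-[(triethylsilyl)oxy]-2-{[(triethylsilyl)oxy]methyl}but-2-enoic acid | CC[Si](CC)(CC)OC/C=C(/C(=O)O)CO[Si](CC)(CC)CC
F13 | step 27 | bis(triethylsilyl) ether of 36 | C/C1=C\[C@H]2OC(=O)[C@@H](C)[C@@H]2[C@H](OC(=O)/C(=C/CO[Si](CC)(CC)CC)CO[Si](CC)(CC)CC)C/C(C)=C/CC1
A1 | alternative 1 | alkynyl epoxy lactone (C9–C10 open) | CC#CCC/C(C)=C/[C@H]1OC(=O)[C@@H](C)[C@@H]1[C@H]2CO2
A2 | alternative 1 | 8β-hydroxy germacra-1(10),4-dien-6,12-olide (identical with 28) | C/C1=C\[C@H]2OC(=O)[C@@H](C)[C@@H]2[C@H](O)C/C(C)=C/CC1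
A3 | alternative 2 | E alkenyl iodide aldehyde ester (C5–C6 open) | I/C=C(\C)CC/C=C(\C)C[C@@H](O[Si](C)(C)C(C)(C)C)[C@H](C=O)[C@H](C)C(=O)OC
A4 | alternative 2 | cyclodecadienol ester | C/C1=C\[C@@H](O)[C@H]([C@H](C)C(=O)OC)[C@H](O[Si](C)(C)C(C)(C)C)C/C(C)=C/CC1
A5 | alternative 3 | 8β-silyloxy eudesm-4-en-6,12-olide 1β-mesylate | C[C@H]1[C@@H]2[C@H](O[Si](C)(C)C(C)(C)C)C[C@]3([C@H](OS(C)(=O)=O)CCC(C)=C3[C@H]2OC1=O)C
A6 | alternative 3 | 8-O-silyl germacra-1(10),4-dien-6,12-olide (identical with 27) | C/C1=C\[C@H]2OC(=O)[C@@H](C)[C@@H]2[C@H](O[Si](C)(C)C(C)(C)C)C/C(C)=C/CC1
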